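Over 2.0 h, Z accumulates in a stirred flask as gas E passes into solution as J and the catalyst Q turns D and J into Z.

    E ⇌ J, rate k1*(csat - [J]) (k1 = 0.017 /s, csat = 63 mM)
    D + J + Q → Q + Z (k2 = 8.5 /M²/s)
    J + Q ⇌ J.Q, settled at all times (K3 = 770 /M)

D 0.80 M; E 63 mM (held); Q 0.80 mM; time 2.0 h

- at the start none of J is dissolved
- run time (flask): 2.0 h

- violet: doubling the amount of Q, all else as stated
- amber: doubling the saturation concentration of E, all else as stated
- red: doubling the transfer coefficient of step 1, all else as stated

- the Z standing at 2.0 h, as a percentage of the D charged
- the change that raises the amount of Z at 2.0 h, in percent of the D charged most ("none" if none brings more than 2 percentage points) (violet / amber / red / none)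
- amount of Z at 2.0 h, in percent of the D charged, after violet

This reckoning keeps its books on D, the limiting reagent: a mole of D charged either stands as D or has become Z. The first entry is J, taken at its saturation value of 63 mM, because the filling time, the reciprocal of the transfer coefficient, is 58.8 s, far shorter than the run. The second entry is the catalyst: J.Q stands to free Q as the binding constant times [J], or 48.5, so the free share is 2.02% and nearly all of the catalyst lies as J.Q, a form outside the working round. Z then forms at k_w[D], where the working constant k_w, the pseudo-first-order constant of D, is the turnover constant times [J] times free Q, here 0.0312 /h. The books close at 6.04% of the charge as Z and 94.0% as D.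

Going round once more, this rate at the full charge of D puts J below saturation by an estimated 0.407 mM, a gap far smaller than the 63 mM of saturation. With [J] at 62.6 mM, the Z entry reads 6.04%. With [J] held at 63 mM, doubling c_Q, the charge of Q, doubles k_w, so violet gives 11.7%. The rise under amber, 0.06 percentage points, is smaller than the margin of 2 points, and red halves the gap. The pick here is violet.

The forecast gives 6% (range 5.7% to 6.3%) and picks violet at 11.6% (range 11% to 12.1%), on the ground that “doubling Q nearly doubles the rate”. Its violet figure stands slightly below this reckoning's.

The simulation gives 6.04% and picks violet, which reaches 11.7%, a gain of 5.7 points; amber adds 0.062 points and red 0 points.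

In this flask, k_w gives D a half-life of 22.3 h, and the run's half-life of D by the step to Z at 2.00 h is 22 h. For a repeat, Z is the reading to watch: k_w puts it at 1.55% at 0.500 h, where the run shows 1.54%. The neighbouring flask, with the same amounts but read at 5.0 h, takes the same k_w, which gives 14.4%. That neighbouring flask stands at 14.4% Z, with 86% of its D left.

The rate constants come from no measurement; the run is a simulation.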